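**Plan**
- Retrosynthesis first removes the late groups: the C8 isovalerate, the C11=C13 methylene and the lactone C12–O bond. The C6 carbinol is then taken back to a ketone.
- Enabling feature: C6 carries oxygen and faces the C1=C10 alkene across the ten-membered ring. A C6–C10 bond drawn in folds the ring into a cis-fused bicyclo[5.3.0]dec-4-ene (five-membered ring C6–C7–C8–C9–C10, seven-membered ring C10–C1–C2–C3–C4=C5–C6) with a tertiary C6 alkoxide and a C1 sulfonate. This is a 1,3-diol monosulfonate that fragments across the fusion bond.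
- The bicycle is cut at C4=C5 (ring-closing metathesis), C5–C6 (vinyl addition), C10–C1 (reductive aldol) and C10–C14 (Morita–Baylis–Hillman), back to a cyclopentenone made from (1R,5S)-2-oxabicyclo[3.3.0]oct-6-en-3-one. C1–C4 and C15 come from 2-methylenepropane-1,3-diol.
- Forward order of rings: cyclopentane (from the lactone), cycloheptene (metathesis), ten-membered ring (scission of the fusion bond), γ-lactone (oxidative lactonisation); then methylenation, ether-to-ester exchange at C8 and desilylation.
- Stereochemistry: C7 and C8 come from the starting lactone. The C1/C10 relative configuration from the chair aldol transition state is turned by the anti-periplanar fragmentation into the ring-cis C1=C10 alkene. The ring-cis C4=C5 alkene comes from the seven-membered ring, and C6 from a chelation-controlled reduction.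

Key step: step 16

Convention: atom numbers are those of the germacrane skeleton of the target (ring C1–C10; lactone carbons C11, C12 (carbonyl), C13 (methylene); C14 on C10; C15 on C4). β is the face of the five-membered ring that carries the C7 side chain, α the opposite face. The target is (6R,7R,8R) with both ring alkenes ring-cis (C2 cis to C9, C3 cis to C6).

**Route**

Step 1
Reactants: 1 2-methylenepropane-1,3-diol
Product: 2 2-[(triisopropylsilyloxy)methyl]prop-2-en-1-ol
Conditions: NaH (1.0 equiv), THF, 0 °C to rt; then TIPSCl, rt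
Reagents that add atoms: triisopropylsilyl chloride, CC(C)[Si](Cl)(C(C)C)C(C)C
Why: One equivalent of NaH turns the symmetric diol into a sparingly soluble monoalkoxide that is silylated once (desymmetrising monosilylation), so the monoether should predominate.

Step 2
Reactants: 2 2-[(triisopropylsilyloxy)methyl]prop-2-en-1-ol
Product: 4 ethyl 4-[(triisopropylsilyloxy)methyl]pent-4-enoate, via ketene acetal 3 (not isolated)
Conditions: MeC(OEt)3 (5 equiv), EtCO2H (cat.), 140 °C, EtOH distilled off
Reagents that add atoms: triethyl orthoacetate, CCOC(C)(OCC)OCC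
Why: Acid-catalysed exchange gives ketene acetal 3, whose [3,3]-sigmatropic shift (Johnson–Claisen rearrangement) places the new C–C bond on the methylene terminus and gives the γ,δ-unsaturated ester holding C1–C4 and C15 without creating a stereocentre.

Step 3
Reactants: 4 ethyl 4-[(triisopropylsilyloxy)methyl]pent-4-enoate
Product: 5 4-[(triisopropylsilyloxy)methyl]pent-4-enal
Conditions: i-Bu2AlH (1.1 equiv), CH2Cl2, −78 °C; aq. potassium sodium tartrate
Reagents that add atoms: none
Why: At −78 °C the tetrahedral aluminium hemiacetal persists until work-up, so the partial reduction of the ester stops at the aldehyde.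

Step 4
Reactants: 6 (1R,5S)-2-oxabicyclo[3.3.0]oct-6-en-3-one
Product: 7 (1R,2S)-2-(2-hydroxyethyl)cyclopent-3-en-1-ol
Conditions: LiAlH4, THF, 0 °C to rt
Reagents that add atoms: none
Why: Hydride reduction of the γ-lactone opens it to the 1,4-diol without touching the alkene or the two stereocentres that become C7 and C8.

Step 5
Reactants: 7 (1R,2S)-2-(2-hydroxyethyl)cyclopent-3-en-1-ol
Product: 8 (1R,2S)-2-[2-(tert-butyldimethylsilyloxy)ethyl]cyclopent-3-en-1-ol
Conditions: TBSCl (1.05 equiv), imidazole, CH2Cl2, −10 to 0 °C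
Reagents that add atoms: tert-butyldimethylsilyl chloride, CC(C)(C)[Si](C)(C)Cl
Why: Silyl ether formation is much faster at the primary C12 hydroxyl than at the secondary ring hydroxyl, so only C12 is capped.

Step 6
Reactants: 8 (1R,2S)-2-[2-(tert-butyldimethylsilyloxy)ethyl]cyclopent-3-en-1-ol
Product: 9 tert-butyl{2-[(1S,5R)-5-(4-methoxybenzyloxy)cyclopent-2-en-1-yl]ethoxy}dimethylsilane
Conditions: NaH, 4-MeOC6H4CH2Cl, Bu4NI (cat.), THF/DMF, 0 °C to rt
Reagents that add atoms: 4-methoxybenzyl chloride, COc1ccc(CCl)cc1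
Why: Williamson etherification of the secondary alkoxide with the benzylic halide puts an oxidatively removable, chelating ether on C8 while the silyl ether is inert to NaH.

Step 7
Reactants: 9 tert-butyl{2-[(1S,5R)-5-(4-methoxybenzyloxy)cyclopent-2-en-1-yl]ethoxy}dimethylsilane
Product: 10 α-epoxide of 9 (C6–C10 oxirane trans to the C7 and C8 substituents)
Conditions: mCPBA, NaHCO3, CH2Cl2, 0 °C to rt
Reagents that add atoms: 3-chloroperbenzoic acid, OOC(=O)c1cccc(Cl)c1
Why: Prilezhaev epoxidation should occur on the ring face opposite the two cis substituents at C7 and C8, which fixes the two oxirane centres (both are erased again by step 9).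

Step 8
Reactants: 10 α-epoxide of 9
Product: 13 allylic alcohol (C6 α-hydroxyl; C9=C10 alkene; C7 and C8 unchanged), via hydroxy selenide 11 (not isolated), via selenoxide 12 (not isolated)
Conditions: (PhSe)2, NaBH4, EtOH, rt to 70 °C; then THF, 30% H2O2, 0 °C to rt
Reagents that add atoms: none
Why: Benzeneselenolate opens the oxirane by SN2 attack at C10, the carbon remote from the cis C7 side chain, and the derived selenoxide undergoes syn-elimination away from the carbinol carbon (epoxide to allylic alcohol transposition by selenide opening and selenoxide elimination), so the oxygen stays on C6 and the alkene moves to C9=C10.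

Step 9
Reactants: 13 allylic alcohol (C6 α-hydroxyl; C9=C10 alkene)
Product: 14 (4R,5R)-5-[2-(tert-butyldimethylsilyloxy)ethyl]-4-(4-methoxybenzyloxy)cyclopent-2-en-1-one
Conditions: Dess–Martin periodinane, NaHCO3, CH2Cl2, 0 °C to rt
Reagents that add atoms: none
Why: Dess–Martin oxidation of the secondary allylic alcohol under buffered, non-basic conditions should give the enone without epimerising C7 or eliminating the C8 ether.

Step 10
Reactants: 14 (4R,5R)-5-[2-(tert-butyldimethylsilyloxy)ethyl]-4-(4-methoxybenzyloxy)cyclopent-2-en-1-one; 15 formaldehyde (as 37% aqueous solution)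
Product: 16 (4R,5R)-5-[2-(tert-butyldimethylsilyloxy)ethyl]-2-(hydroxymethyl)-4-(4-methoxybenzyloxy)cyclopent-2-en-1-one
Conditions: imidazole (1 equiv), THF/H2O (1:1), rt
Reagents that add atoms: none
Why: In this Morita–Baylis–Hillman reaction imidazole adds reversibly to the β-unsubstituted enone, the resulting enolate attacks formaldehyde at C10 and the amine is expelled, so C14 enters at the α-carbon under conditions too weakly basic to epimerise C7.

Step 11
Reactants: 16 (4R,5R)-5-[2-(tert-butyldimethylsilyloxy)ethyl]-2-(hydroxymethyl)-4-(4-methoxybenzyloxy)cyclopent-2-en-1-one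
Product: 17 (4R,5R)-5-[2-(tert-butyldimethylsilyloxy)ethyl]-4-(4-methoxybenzyloxy)-2-[(triisopropylsilyloxy)methyl]cyclopent-2-en-1-one
Conditions: TIPSCl, imidazole, DMF, rt
Reagents that add atoms: triisopropylsilyl chloride, CC(C)[Si](Cl)(C(C)C)C(C)C
Why: Standard silylation of the primary alcohol gives the C14 ether the same bulky silyl group as C15, so that both can be removed together in the last step.

Step 12
Reactants: 17 (4R,5R)-5-[2-(tert-butyldimethylsilyloxy)ethyl]-4-(4-methoxybenzyloxy)-2-[(triisopropylsilyloxy)methyl]cyclopent-2-en-1-one; 5 4-[(triisopropylsilyloxy)methyl]pent-4-enal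
Product: 19 aldol adduct (C6 ketone; quaternary C10 with C14 β and the C1 carbinol arm α; C1 hydroxyl syn to C14 along C6–C10–C1–C2), via lithium enolate 18 (not isolated)
Conditions: LiBH(s-Bu)3 (1.05 equiv), THF, −78 °C; then 5, −78 °C; sat. aq. NH4Cl at −78 °C
Reagents that add atoms: none
Why: In this reductive aldol reaction 1,4-hydride delivery to the β-unsubstituted enone gives the C6–C10 enolate regiospecifically, which should add to 5 through a closed chair (Zimmerman–Traxler) transition state on the α face, away from the C7 side chain and C8 ether (setting C10), with ring carbon C9 anti to the new hydroxyl as expected for a cyclic E-enolate (setting C1).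

Step 13
Reactants: 19 aldol adduct; 20 vinylmagnesium bromide (CH2=CHMgBr)
Product: 21 vinyl carbinol diol (C6 β-hydroxyl and α-vinyl; other centres as in 19)
Conditions: CeCl3 (anhydrous, 3 equiv), 20 (3 equiv), THF, −78 to −40 °C; aq. NH4Cl
Reagents that add atoms: none
Why: The weakly basic organocerium reagent first deprotonates the C1 hydroxyl and then adds 1,2 to the hindered, enolisable ketone, and attack on the α face, away from the C7 side chain, the C8 ether and C14 on the β face, should place the vinyl group cis to the C1 arm (setting C6).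

Step 14
Reactants: 21 vinyl carbinol diol
Product: 22 cis-fused bicyclo[5.3.0]dec-4-ene-1,6-diol (hydroazulene diol; C6–C10 fusion bond; C4=C5 alkene)
Conditions: second-generation Grubbs catalyst RuCl2(=CHPh)(H2IMes)(PCy3) (10 mol %), toluene (5 mM), 80 °C
Reagents that add atoms: none
Why: Ring-closing metathesis joins the C6 vinyl group and the 1,1-disubstituted C4 alkene, both held on the α face, with loss of ethene; the seven-membered ring can hold only the ring-cis C4=C5 alkene, and the free tertiary allylic hydroxyl is tolerated.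

Step 15
Reactants: 22 cis-fused hydroazulene diol
Product: 23 C1 methanesulfonate of 22 (tertiary C6 hydroxyl free)
Conditions: MsCl (1.3 equiv), Et3N, CH2Cl2, −20 to 0 °C
Reagents that add atoms: methanesulfonyl chloride, CS(=O)(=O)Cl
Why: Mesylation through sulfene is fast at the secondary C1 hydroxyl and does not occur at the tertiary C6 hydroxyl under these conditions, giving the 1,3-diol monosulfonate with retention at C1.

Step 16
Reactants: 23 C1 methanesulfonate of the hydroazulene diol
Product: 25 ten-membered 1(10),4-dien-6-one with both alkenes ring-cis (C7 and C8 as in the target), via potassium alkoxide 24 (not isolated)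
Conditions: KN(SiMe3)2 (1.05 equiv), THF, −78 to 0 °C; pH 7 phosphate buffer
Reagents that add atoms: none
Why: The base removes the tertiary C6 hydroxyl proton, and in alkoxide 24 the oxygen lone pair pushes into the C6–C10 σ bond, which lies anti-periplanar to the pseudo-equatorial C1–OMs bond, so C6=O and C1=C10 form while methanesulfonate leaves in one concerted event (Grob fragmentation in its Wharton form, known for cyclic 1,3-diol monosulfonates). The ten-membered ring is not closed by bond formation but uncovered by scission of the bond shared by the five- and seven-membered rings, so no cyclisation mode, dilution or macrocyclisation entropy is involved. No stereocentre is created, since C1, C6 and C10 all become trigonal; the C1=C10 geometry follows stereospecifically from the C1/C10 relative configuration set in step 12 (C2 gauche to C9 and anti to C14 in the reacting conformer), and the ring-cis C4=C5 alkene is carried over from the cycloheptene. The step needs fragmentation to outrun oxetane formation, E2 loss of the mesylate and enolisation of the new ketone at C7 next to the C8 ether. The rigid cis-fused bicycle holds the three bonds in line, the potassium counter-ion makes the alkoxide a strong donor, and one equivalent of base at low temperature leaves none for the product.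

Step 17
Reactants: 25 ten-membered 1(10),4-dien-6-one
Product: 26 6α-alcohol (6R; hydroxyl syn to the C7 side chain along C5–C6–C7–C8)
Conditions: Zn(BH4)2, Et2O, −30 to 0 °C
Reagents that add atoms: none
Why: Zn(BH4)2 reduces the enone 1,2, and its zinc ion should bridge the C6 carbonyl and the C8 benzylic ether oxygen in a six-membered chelate, so that hydride enters on the chelate face opposite the C7 side chain (chelation-controlled reduction of an α-substituted β-alkoxy ketone) and sets the C6 configuration needed for the trans-fused lactone.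

Step 18
Reactants: 26 6α-alcohol
Product: 27 6,12-diol (C14 and C15 silyl ethers and C8 ether retained)
Conditions: PPTS (cat.), MeOH, rt
Reagents that add atoms: none
Why: Mild acid-catalysed methanolysis cleaves the primary tert-butyldimethylsilyl ether far faster than the two bulkier triisopropylsilyl ethers, so only C12 is freed.

Step 19
Reactants: 27 6,12-diol
Product: 30 trans-fused 6α,12-olide (saturated C11), via hydroxy aldehyde 28 (not isolated), via lactol 29 (not isolated)
Conditions: TEMPO (20 mol %), PhI(OAc)2 (2.5 equiv), CH2Cl2, rt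
Reagents that add atoms: none
Why: The oxoammonium species from TEMPO oxidises the primary alcohol first, the aldehyde closes onto the C6 hydroxyl as a lactol and this is oxidised again (oxidative lactonisation of a 1,4-diol), so the C6–O bond and the ring fusion set in step 17 are kept.

Step 20
Reactants: 30 trans-fused 6α,12-olide
Product: 32 11-(dimethylaminomethyl) lactone (Mannich base; C11 configuration immaterial), via lithium enolate 31 (not isolated)
Conditions: LiN(i-Pr)2, THF, −78 °C; then CH2=NMe2+ I−, −78 °C to rt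
Reagents that add atoms: N,N-dimethylmethyleneiminium iodide (Eschenmoser's salt), C=[N+](C)C.[I-]
Why: Deprotonation of the lactone at C11 and Mannich reaction of the enolate with the preformed iminium salt introduces C13, and no other position is enolisable.

Step 21
Reactants: 32 11-(dimethylaminomethyl) lactone
Product: 34 α-methylene lactone (C8 4-methoxybenzyl ether; C14 and C15 triisopropylsilyl ethers), via ammonium iodide 33 (not isolated)
Conditions: MeI, MeOH, rt; then NaHCO3, CH2Cl2/H2O, rt
Reagents that add atoms: none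
Why: Exhaustive methylation turns the amine into a leaving group and mild base then triggers β-elimination of trimethylamine (Hofmann-type elimination) to the exocyclic C11=C13 alkene.

Step 22
Reactants: 34 α-methylene lactone
Product: 35 C8 alcohol
Conditions: DDQ, CH2Cl2/pH 7 buffer (10:1), 0 °C
Reagents that add atoms: none
Why: DDQ oxidises the electron-rich 4-methoxybenzyl ether to an oxocarbenium ion that water hydrolyses (oxidative benzyl ether cleavage), which frees the C8 hydroxyl under neutral conditions that spare the silyl ethers, the alkenes and the methylene lactone.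

Step 23
Reactants: 35 C8 alcohol
Product: 36 C8 isovalerate (C14 and C15 triisopropylsilyl ethers)
Conditions: (Me2CHCH2CO)2O, Et3N, DMAP (cat.), CH2Cl2, 0 °C to rt
Reagents that add atoms: 3-methylbutanoic anhydride, CC(C)CC(=O)OC(=O)CC(C)C
Why: DMAP-catalysed acylation of the secondary alcohol with the anhydride proceeds with retention at C8 and is run directly after step 22 so that the free C8 hydroxyl has little chance to translactonise.

Step 24
Reactants: 36 C8 isovalerate
Product: 37 CNP0199826.1 (target)
Conditions: HF·pyridine, pyridine, THF, 0 °C to rt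
Reagents that add atoms: none
Why: Buffered HF·pyridine cleaves both primary allylic silyl ethers through Si–F bond formation (fluoride desilylation) without the basic conditions that could add to the methylene lactone or move the C8 ester.

**Compound list**

1 | 2-methylenepropane-1,3-diol | C=C(CO)CO | starting material
2 | 2-[(triisopropylsilyloxy)methyl]prop-2-en-1-ol | C=C(CO)CO[Si](C(C)C)(C(C)C)C(C)C | intermediate
3 | mixed ketene acetal, 1-ethoxy-1-{2-[(triisopropylsilyloxy)methyl]allyloxy}ethene (not isolated) | C=C(OCC)OCC(=C)CO[Si](C(C)C)(C(C)C)C(C)C | intermediate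
4 | ethyl 4-[(triisopropylsilyloxy)methyl]pent-4-enoate | CCOC(=O)CCC(=C)CO[Si](C(C)C)(C(C)C)C(C)C | intermediate
5 | 4-[(triisopropylsilyloxy)methyl]pent-4-enal (C1–C4 and C15) | O=CCCC(=C)CO[Si](C(C)C)(C(C)C)C(C)C | intermediate
6 | (1R,5S)-2-oxabicyclo[3.3.0]oct-6-en-3-one | O=C1C[C@H]2C=CC[C@H]2O1 | starting material
7 | (1R,2S)-2-(2-hydroxyethyl)cyclopent-3-en-1-ol | OCC[C@H]1C=CC[C@H]1O | intermediate
8 | (1R,2S)-2-[2-(tert-butyldimethylsilyloxy)ethyl]cyclopent-3-en-1-ol | CC(C)(C)[Si](C)(C)OCC[C@H]1C=CC[C@H]1O | intermediate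
9 | tert-butyl{2-[(1S,5R)-5-(4-methoxybenzyloxy)cyclopent-2-en-1-yl]ethoxy}dimethylsilane | CC(C)(C)[Si](C)(C)OCC[C@H]1C=CC[C@H]1OCc1ccc(OC)cc1 | intermediate
10 | α-epoxide of 9 (C6–C10 oxirane trans to the C7 and C8 substituents) | CC(C)(C)[Si](C)(C)OCC[C@H]1[C@@H]2O[C@@H]2C[C@H]1OCc1ccc(OC)cc1 | intermediate
11 | trans-hydroxy selenide (C6 α-OH, C10 β-SePh) (not isolated) | CC(C)(C)[Si](C)(C)OCC[C@H]1[C@H](O)[C@@H]([Se]c2ccccc2)C[C@H]1OCc1ccc(OC)cc1 | intermediate
12 | selenoxide of 11 (not isolated; selenium centre undefined) | CC(C)(C)[Si](C)(C)OCC[C@H]1[C@H](O)[C@@H]([Se](=O)c2ccccc2)C[C@H]1OCc1ccc(OC)cc1 | intermediate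
13 | allylic alcohol (C6 α-OH, C9=C10; C7 side chain and C8 ether cis) | CC(C)(C)[Si](C)(C)OCC[C@H]1[C@H](O)C=C[C@H]1OCc1ccc(OC)cc1 | intermediate
14 | (4R,5R)-5-[2-(tert-butyldimethylsilyloxy)ethyl]-4-(4-methoxybenzyloxy)cyclopent-2-en-1-one | CC(C)(C)[Si](C)(C)OCC[C@H]1C(=O)C=C[C@H]1OCc1ccc(OC)cc1 | intermediate
15 | formaldehyde | C=O | starting material
16 | (4R,5R)-5-[2-(tert-butyldimethylsilyloxy)ethyl]-2-(hydroxymethyl)-4-(4-methoxybenzyloxy)cyclopent-2-en-1-one | CC(C)(C)[Si](C)(C)OCC[C@H]1C(=O)C(CO)=C[C@H]1OCc1ccc(OC)cc1 | intermediate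
17 | (4R,5R)-5-[2-(tert-butyldimethylsilyloxy)ethyl]-4-(4-methoxybenzyloxy)-2-[(triisopropylsilyloxy)methyl]cyclopent-2-en-1-one | CC(C)(C)[Si](C)(C)OCC[C@H]1C(=O)C(CO[Si](C(C)C)(C(C)C)C(C)C)=C[C@H]1OCc1ccc(OC)cc1 | intermediate
18 | lithium C6–C10 enolate from 17 (not isolated) | CC(C)(C)[Si](C)(C)OCC[C@H]1C(O[Li])=C(CO[Si](C(C)C)(C(C)C)C(C)C)C[C@H]1OCc1ccc(OC)cc1 | intermediate
19 | aldol adduct: cyclopentanone with quaternary C10 (C14H2OTIPS β, C1 carbinol arm α; C1–OH syn to C14 along C6–C10–C1–C2) | CC(C)(C)[Si](C)(C)OCC[C@H]1C(=O)[C@](CO[Si](C(C)C)(C(C)C)C(C)C)([C@@H](O)CCC(=C)CO[Si](C(C)C)(C(C)C)C(C)C)C[C@H]1OCc1ccc(OC)cc1 | intermediate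
20 | vinylmagnesium bromide | C=C[Mg]Br | starting material
21 | vinyl carbinol diol (C6 β-OH, α-vinyl; C1–OH as in 19) | CC(C)(C)[Si](C)(C)OCC[C@H]1[C@](O)(C=C)[C@](CO[Si](C(C)C)(C(C)C)C(C)C)([C@@H](O)CCC(=C)CO[Si](C(C)C)(C(C)C)C(C)C)C[C@H]1OCc1ccc(OC)cc1 | intermediate
22 | cis-fused bicyclo[5.3.0]dec-4-ene-1,6-diol (C6–C10 fusion; 6β-OH, 14-OTIPS β, 8β-OPMB, 7β-CH2CH2OTBS) | O[C@@]12C=C(CO[Si](C(C)C)(C(C)C)C(C)C)CC[C@H](O)[C@]1(CO[Si](C(C)C)(C(C)C)C(C)C)C[C@@H](OCc3ccc(OC)cc3)[C@H]2CCO[Si](C)(C)C(C)(C)C | intermediate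
23 | C1 methanesulfonate of 22 (fragmentation precursor) | O[C@@]12C=C(CO[Si](C(C)C)(C(C)C)C(C)C)CC[C@H](OS(C)(=O)=O)[C@]1(CO[Si](C(C)C)(C(C)C)C(C)C)C[C@@H](OCc3ccc(OC)cc3)[C@H]2CCO[Si](C)(C)C(C)(C)C | intermediate
24 | potassium C6 alkoxide of 23 (not isolated) | [K]O[C@@]12C=C(CO[Si](C(C)C)(C(C)C)C(C)C)CC[C@H](OS(C)(=O)=O)[C@]1(CO[Si](C(C)C)(C(C)C)C(C)C)C[C@@H](OCc3ccc(OC)cc3)[C@H]2CCO[Si](C)(C)C(C)(C)C | intermediate
25 | ten-membered 1(10),4-dien-6-one, both alkenes ring-cis (8-OPMB, 12-OTBS, 14- and 15-OTIPS) | O=C1/C=C(/CO[Si](C(C)C)(C(C)C)C(C)C)CC/C=C(/CO[Si](C(C)C)(C(C)C)C(C)C)C[C@@H](OCc2ccc(OC)cc2)[C@H]1CCO[Si](C)(C)C(C)(C)C | intermediate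
26 | 6α-alcohol (6R) from 25 | O[C@@H]1/C=C(/CO[Si](C(C)C)(C(C)C)C(C)C)CC/C=C(/CO[Si](C(C)C)(C(C)C)C(C)C)C[C@@H](OCc2ccc(OC)cc2)[C@H]1CCO[Si](C)(C)C(C)(C)C | intermediate
27 | 6,12-diol | O[C@@H]1/C=C(/CO[Si](C(C)C)(C(C)C)C(C)C)CC/C=C(/CO[Si](C(C)C)(C(C)C)C(C)C)C[C@@H](OCc2ccc(OC)cc2)[C@H]1CCO | intermediate
28 | 6-hydroxy-12-aldehyde (not isolated) | O[C@@H]1/C=C(/CO[Si](C(C)C)(C(C)C)C(C)C)CC/C=C(/CO[Si](C(C)C)(C(C)C)C(C)C)C[C@@H](OCc2ccc(OC)cc2)[C@H]1CC=O | intermediate
29 | 6,12-lactol (not isolated; C12 undefined) | OC1O[C@@H]2/C=C(/CO[Si](C(C)C)(C(C)C)C(C)C)CC/C=C(/CO[Si](C(C)C)(C(C)C)C(C)C)C[C@@H](OCc3ccc(OC)cc3)[C@H]2C1 | intermediate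
30 | trans-fused 6α,12-olide (C11 saturated) | O=C1O[C@@H]2/C=C(/CO[Si](C(C)C)(C(C)C)C(C)C)CC/C=C(/CO[Si](C(C)C)(C(C)C)C(C)C)C[C@@H](OCc3ccc(OC)cc3)[C@H]2C1 | intermediate
31 | lithium enolate of 30 (not isolated) | [Li]OC1O[C@@H]2/C=C(/CO[Si](C(C)C)(C(C)C)C(C)C)CC/C=C(/CO[Si](C(C)C)(C(C)C)C(C)C)C[C@@H](OCc3ccc(OC)cc3)[C@H]2C=1 | intermediate
32 | 11-(dimethylaminomethyl) lactone (C11 undefined) | CN(C)CC1C(=O)O[C@@H]2/C=C(/CO[Si](C(C)C)(C(C)C)C(C)C)CC/C=C(/CO[Si](C(C)C)(C(C)C)C(C)C)C[C@@H](OCc3ccc(OC)cc3)[C@@H]12 | intermediate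
33 | trimethylammonium iodide of 32 (not isolated) | C[N+](C)(C)CC1C(=O)O[C@@H]2/C=C(/CO[Si](C(C)C)(C(C)C)C(C)C)CC/C=C(/CO[Si](C(C)C)(C(C)C)C(C)C)C[C@@H](OCc3ccc(OC)cc3)[C@@H]12.[I-] | intermediate
34 | α-methylene lactone (8-OPMB; 14- and 15-OTIPS) | C=C1C(=O)O[C@@H]2/C=C(/CO[Si](C(C)C)(C(C)C)C(C)C)CC/C=C(/CO[Si](C(C)C)(C(C)C)C(C)C)C[C@@H](OCc3ccc(OC)cc3)[C@@H]12 | intermediate
35 | C8 alcohol | C=C1C(=O)O[C@@H]2/C=C(/CO[Si](C(C)C)(C(C)C)C(C)C)CC/C=C(/CO[Si](C(C)C)(C(C)C)C(C)C)C[C@@H](O)[C@@H]12 | intermediate
36 | C8 isovalerate, 14,15-bis(triisopropylsilyl) ether | C=C1C(=O)O[C@@H]2/C=C(/CO[Si](C(C)C)(C(C)C)C(C)C)CC/C=C(/CO[Si](C(C)C)(C(C)C)C(C)C)C[C@@H](OC(=O)CC(C)C)[C@@H]12 | intermediate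
37 | CNP0199826.1, (6R,7R,8R)-8-isovaleryloxy-14,15-dihydroxygermacra-1(10),4,11(13)-trien-6,12-olide with both ring alkenes ring-cis | C=C1C(=O)O[C@@H]2/C=C(/CO)CC/C=C(/CO)C[C@@H](OC(=O)CC(C)C)[C@@H]12 | target

**Step count and risks**

Total step count: 24. Longest linear sequence: 21 steps (steps 4–24, from lactone 6). The aldehyde branch (steps 1–3) joins at step 12.

Steps most likely to fail:

Step 12 (reductive aldol). Hydride may add 1,2 instead of 1,4. The metal enolate may expel triisopropylsilanolate from C14 before the aldehyde arrives. The aldolate may revert, or C1 may form with poor selectivity. The fallback sets out from 17. RhCl(PPh3)3-catalysed 1,4-hydrosilylation with Et3SiH (THF, 50 °C) would give the triethylsilyl enol ether F1, a neutral and isolable C6=C10 enol derivative that cannot eliminate. Mukaiyama aldol addition of F1 to aldehyde 5 (BF3·OEt2, CH2Cl2, −78 °C) would then form the C10–C1 bond without a free enolate or aldolate and return to 19 after aqueous work-up. The open transition state may lower the preference at C1, so the C1 epimers would be separated at that point.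

Step 16 (fragmentation). If the conformer with the mesylate anti to the fusion bond is thinly populated, the alkoxide may instead displace the mesylate to an oxetane, or the mesylate may be lost by elimination towards C2. The new ketone may also lose 4-methoxybenzyl alcohol after enolisation at C7. The fallback sets out from 22 and keeps the same C6–C10 scission. Dess–Martin oxidation of the secondary C1 hydroxyl would give the 6-hydroxy-1-ketone F2. KN(SiMe3)2 with N-phenylbis(trifluoromethanesulfonimide) in THF at −78 °C would induce retro-aldol cleavage of the fusion bond, which needs only overlap with the C1 carbonyl, and trap the C1 enolate as the ten-membered enol triflate F3. Its ring-cis geometry is expected from the same conformer that places C2 next to C9. Reduction of the triflate (Pd(OAc)2, PPh3, Bu3N, HCO2H, DMF, 60 °C) with retention would come back to the route at 25.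

Step 17 (C6 reduction). The ten-membered ring may not allow the C6 carbonyl/C8 ether chelate. Hydride would then attack anti to C8 past the C7 hydrogen (Felkin–Anh sense) and give the C6 epimer, which leads to a cis-fused lactone. The fallback sets out from 25 and turns this preference to use. Reduction under non-chelating conditions (NaBH4, CeCl3·7H2O, MeOH, −78 °C, Luche reduction) would be run on purpose to make the 6-epi alcohol F4. Mitsunobu reaction with 4-nitrobenzoic acid (PPh3, diisopropyl azodicarboxylate, toluene, 0 °C) would invert C6 to give the 6α 4-nitrobenzoate F5. Methanolysis (K2CO3, MeOH, 0 °C) would return to the route at 26.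

**Further compounds**

F1 | step 12 | triethylsilyl enol ether of the C9,C10-saturated ketone (C6–OSiEt3, C6=C10) | CC(C)(C)[Si](C)(C)OCC[C@H]1C(O[Si](CC)(CC)CC)=C(CO[Si](C(C)C)(C(C)C)C(C)C)C[C@H]1OCc1ccc(OC)cc1
F2 | step 16 | cis-fused 6-hydroxybicyclo[5.3.0]dec-4-en-1-one (C1 ketone of 22) | O[C@@]12C=C(CO[Si](C(C)C)(C(C)C)C(C)C)CCC(=O)[C@]1(CO[Si](C(C)C)(C(C)C)C(C)C)C[C@@H](OCc3ccc(OC)cc3)[C@H]2CCO[Si](C)(C)C(C)(C)C
F3 | step 16 | ten-membered 4-en-6-one C1 enol triflate (C1=C10 ring-cis) | O=C1/C=C(/CO[Si](C(C)C)(C(C)C)C(C)C)CC/C(OS(=O)(=O)C(F)(F)F)=C(/CO[Si](C(C)C)(C(C)C)C(C)C)C[C@@H](OCc2ccc(OC)cc2)[C@H]1CCO[Si](C)(C)C(C)(C)C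
F4 | step 17 | 6-epi alcohol (6β-hydroxyl) | O[C@H]1/C=C(/CO[Si](C(C)C)(C(C)C)C(C)C)CC/C=C(/CO[Si](C(C)C)(C(C)C)C(C)C)C[C@@H](OCc2ccc(OC)cc2)[C@H]1CCO[Si](C)(C)C(C)(C)C
F5 | step 17 | 6α 4-nitrobenzoate | O=C(O[C@@H]1/C=C(/CO[Si](C(C)C)(C(C)C)C(C)C)CC/C=C(/CO[Si](C(C)C)(C(C)C)C(C)C)C[C@@H](OCc2ccc(OC)cc2)[C@H]1CCO[Si](C)(C)C(C)(C)C)c1ccc(cc1)[N+](=O)[O-]
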